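**Retrosynthetic overview**
- The target comes from its enol methyl ether by O‑demethylation; the ether comes from bridgehead acylation of the bicyclo[3.3.1]nonane core with (R)‑2‑methylbutanoyl chloride, so the acyl C–C bond is made last.
- The core comes from a 5‑acetyl‑5‑prenylcyclopentanone in one flask: Claisen acetylation and dianion aldol close ring A (C2–C3, C1–C9), then an iodine(III)‑triggered 1,2‑shift of C8 from C9 to C1 expands the cyclopentane into ring B.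
- The acetyl ketone comes from the cyclopentanone by C5 acetylation, then C5 prenylation anti to the C7 prenyl group (this gives the 7‑endo relationship of the target).
- The cyclopentanone comes from 2‑methylcyclopent‑2‑enone by catalytic asymmetric conjugate addition/enolate alkylation (sets C7 and C8) and an alkene isomerisation.
- Ring order: five‑membered template (bought) → ring A → ring B, with A and B formed in the same operation.

Assumption: Grignard reagent 2 (from commercial 4‑bromo‑2‑methylbut‑1‑ene and Mg), LDA, iodide 3 and (R)‑2‑methylbutanoyl chloride 14 (from the commercial single‑enantiomer acid) are bought or taken from stock and are not counted as steps; the side‑chain centre is R, as the target SMILES requires.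

Notation: core numbering in the text is C1 = bridgehead that finally carries the acyl group, C2–C4 = enolised β‑diketone carbons, C5 = prenylated bridgehead, C6 = CH2, C7 = CH(prenyl), C8 = C(Me)(4‑methylpent‑3‑enyl), C9 = bridging C=O.

**Step 1**
Reactants: 1 2‑methylcyclopent‑2‑en‑1‑one; 2 (3‑methylbut‑3‑en‑1‑yl)magnesium bromide; 3 5‑iodo‑2‑methylpent‑2‑ene
Product: 5 (2R,3S)‑2‑methyl‑3‑(3‑methylbut‑3‑en‑1‑yl)‑2‑(4‑methylpent‑3‑en‑1‑yl)cyclopentan‑1‑one, via magnesium enolate 4 (not isolated)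
Conditions: Cu(OTf)2 (3 mol %), chiral imidazolinium NHC ligand L* (4 mol %, the enantiomer that gives the 3S adduct), Et2O, −30 °C; then 3, HMPA, THF, −30 → 23 °C
Reagents that add atoms: none
Why: Copper‑catalysed asymmetric conjugate addition of the Grignard reagent sets C3 (S) under ligand control, and the regiodefined magnesium enolate 4 is alkylated in situ anti to the new C3 chain, giving the 2,3‑trans quaternary centre (2R).

**Step 2**
Reactants: 5 (2R,3S)‑2‑methyl‑3‑(3‑methylbut‑3‑en‑1‑yl)‑2‑(4‑methylpent‑3‑en‑1‑yl)cyclopentan‑1‑one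
Product: 6 (2R,3R)‑2‑methyl‑3‑(3‑methylbut‑2‑en‑1‑yl)‑2‑(4‑methylpent‑3‑en‑1‑yl)cyclopentan‑1‑one
Conditions: Co(salen‑tBu4)Cl (3 mol %), PhSiH3 (6 mol %), benzene, 23 °C
Reagents that add atoms: none
Why: Cobalt–salen hydrogen‑atom‑transfer alkene isomerisation moves the terminal 1,1‑disubstituted alkene one position to the more stable trisubstituted prenyl alkene, leaving the other alkene and both stereocentres untouched (the descriptor at C3 changes only through CIP priorities).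

**Step 3**
Reactants: 6 (2R,3R)‑2‑methyl‑3‑(3‑methylbut‑2‑en‑1‑yl)‑2‑(4‑methylpent‑3‑en‑1‑yl)cyclopentan‑1‑one
Product: 7 (2R,3S)‑5‑acetyl‑2‑methyl‑3‑(3‑methylbut‑2‑en‑1‑yl)‑2‑(4‑methylpent‑3‑en‑1‑yl)cyclopentan‑1‑one (C5 epimers/enol tautomers)
Conditions: MgBr2·OEt2 (2.5 equiv), i‑Pr2NEt (3 equiv), 1‑acetyl‑1H‑benzotriazole (1.3 equiv), CH2Cl2, 23 °C
Reagents that add atoms: 1‑acetyl‑1H‑benzotriazole, CC(=O)n1nnc2ccccc12
Why: Soft‑enolisation C‑acylation (crossed Claisen type) occurs at C5, the only enolisable α‑carbon; the new centre is left as a mixture because it is reset in step 4.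

**Step 4**
Reactants: 7 (2R,3S)‑5‑acetyl‑2‑methyl‑3‑(3‑methylbut‑2‑en‑1‑yl)‑2‑(4‑methylpent‑3‑en‑1‑yl)cyclopentan‑1‑one; 8 1‑bromo‑3‑methylbut‑2‑ene
Product: 9 (2R,3S,5S)‑5‑acetyl‑2‑methyl‑3,5‑bis(3‑methylbut‑2‑en‑1‑yl)‑2‑(4‑methylpent‑3‑en‑1‑yl)cyclopentan‑1‑one
Conditions: K2CO3, acetone, 50 °C
Reagents that add atoms: none
Why: C‑alkylation of the cyclic β‑diketone enolate creates the C5 quaternary centre, with prenyl bromide attacking the face anti to the C3 prenyl group so that prenyl ends trans and acetyl cis to it (5S), as the target requires.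

**Step 5**
Reactants: 9 (2R,3S,5S)‑5‑acetyl‑2‑methyl‑3,5‑bis(3‑methylbut‑2‑en‑1‑yl)‑2‑(4‑methylpent‑3‑en‑1‑yl)cyclopentan‑1‑one
Product: 12 (1R,5S,7S,8R)‑4‑hydroxy‑8‑methyl‑5,7‑bis(3‑methylbut‑2‑en‑1‑yl)‑8‑(4‑methylpent‑3‑en‑1‑yl)bicyclo[3.3.1]non‑3‑ene‑2,9‑dione, via acetoacetyl triketone 10 (not isolated), via cis‑hydrindane aldol 11 (not isolated)
Conditions: LDA (2.2 equiv), THF, −78 °C; 1‑acetyl‑1H‑benzotriazole (1.3 equiv); LDA (1.3 equiv), −78 → 0 °C; then MeOH, PhI(OAc)2 (1.2 equiv), 0 → 23 °C, same flask; aq. HCl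
Reagents that add atoms: 1‑acetyl‑1H‑benzotriazole, CC(=O)n1nnc2ccccc12
Why: Proposed new method: the kinetic acetyl enolate of 9 is C‑acylated to triketone 10, whose 1,3‑diketone dianion closes ring A by 6‑exo aldol addition of its terminal carbon to the C9 ketone on the face carrying the chain (11); PhI(OAc)2 then forms the C3‑iodonium diketone, and alkoxide‑driven 1,2‑shift of the tertiary C8 from C9 to C1 with SN2′‑type loss of PhI (vinylogous semipinacol) turns the cyclopentane into ring B, with retention at C8 and C1 fixed by the bicycle (C5, bearing the acyl carbon, migrates poorly); the closest known chemistry is β‑diketone dianion aldol cyclisation and iodine(III)‑mediated oxidative ring expansion of β‑hydroxy‑1,3‑diketones.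

**Step 6**
Reactants: 12 (1R,5S,7S,8R)‑4‑hydroxy‑8‑methyl‑5,7‑bis(3‑methylbut‑2‑en‑1‑yl)‑8‑(4‑methylpent‑3‑en‑1‑yl)bicyclo[3.3.1]non‑3‑ene‑2,9‑dione
Product: 13 (1S,5R,6R,7S)‑4‑methoxy‑6‑methyl‑1,7‑bis(3‑methylbut‑2‑en‑1‑yl)‑6‑(4‑methylpent‑3‑en‑1‑yl)bicyclo[3.3.1]non‑3‑ene‑2,9‑dione (OMe on the carbon next to the C–H bridgehead)
Conditions: Me2SO4, K2CO3, acetone, 23 °C; chromatographic removal of the minor O‑regioisomer
Reagents that add atoms: dimethyl sulfate, COS(=O)(=O)OC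
Why: O‑Methylation of the vinylogous acid (Williamson type) is expected to favour the less hindered oxygen beside the unsubstituted bridgehead, which places OMe where it can direct the next lithiation; no stereocentre is affected.

**Step 7**
Reactants: 13 (1S,5R,6R,7S)‑4‑methoxy‑6‑methyl‑1,7‑bis(3‑methylbut‑2‑en‑1‑yl)‑6‑(4‑methylpent‑3‑en‑1‑yl)bicyclo[3.3.1]non‑3‑ene‑2,9‑dione; 14 (R)‑2‑methylbutanoyl chloride
Product: 16 (1S,5R,6R,7S)‑4‑methoxy‑6‑methyl‑5‑[(2R)‑2‑methylbutanoyl]‑1,7‑bis(3‑methylbut‑2‑en‑1‑yl)‑6‑(4‑methylpent‑3‑en‑1‑yl)bicyclo[3.3.1]non‑3‑ene‑2,9‑dione, via bridgehead organolithium 15 (not isolated)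
Conditions: LDA (1.1 equiv), THF, −78 °C; then cannulated into 14 (2 equiv), THF, −78 °C
Reagents that add atoms: none
Why: Kinetic bridgehead lithiation α to the C9 ketone and the methoxy‑bearing enol ether carbon (known for bicyclo[3.3.1]nonane‑trione enol ethers) followed by acylation of the non‑invertible carbanion 15 gives the C1 ketone with retention, and inverse addition at −78 °C is meant to let acylation outrun ketene formation so the side‑chain centre stays R.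

**Step 8**
Reactants: 16 (1S,5R,6R,7S)‑4‑methoxy‑6‑methyl‑5‑[(2R)‑2‑methylbutanoyl]‑1,7‑bis(3‑methylbut‑2‑en‑1‑yl)‑6‑(4‑methylpent‑3‑en‑1‑yl)bicyclo[3.3.1]non‑3‑ene‑2,9‑dione
Product: 17 (1S,5S,7S,8R)‑4‑hydroxy‑8‑methyl‑1‑[(2R)‑2‑methylbutanoyl]‑5,7‑bis(3‑methylbut‑2‑en‑1‑yl)‑8‑(4‑methylpent‑3‑en‑1‑yl)bicyclo[3.3.1]non‑3‑ene‑2,9‑dione (CNP0268336.1)
Conditions: LiCl, DMSO, 120 °C; then H2O
Reagents that add atoms: none
Why: Chloride‑mediated SN2 O‑demethylation of the vinylogous methyl ester (Krapcho type, non‑basic) frees the enolised β‑diketone without touching the bridgehead acyl ketone or its α‑stereocentre.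

**Compound list**
1 | 2‑methylcyclopent‑2‑en‑1‑one | CC1=CCCC1=O | starting material
2 | (3‑methylbut‑3‑en‑1‑yl)magnesium bromide | CC(=C)CC[Mg]Br | starting material
3 | 5‑iodo‑2‑methylpent‑2‑ene | CC(C)=CCCI | starting material
4 | bromomagnesium (3S)‑2‑methyl‑3‑(3‑methylbut‑3‑en‑1‑yl)cyclopent‑1‑en‑1‑olate | Br[Mg]OC1=C(C)[C@@H](CCC(C)=C)CC1 | intermediate
5 | (2R,3S)‑2‑methyl‑3‑(3‑methylbut‑3‑en‑1‑yl)‑2‑(4‑methylpent‑3‑en‑1‑yl)cyclopentan‑1‑one | O=C1CC[C@H](CCC(C)=C)[C@@]1(C)CCC=C(C)C | intermediate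
6 | (2R,3R)‑2‑methyl‑3‑(3‑methylbut‑2‑en‑1‑yl)‑2‑(4‑methylpent‑3‑en‑1‑yl)cyclopentan‑1‑one | O=C1CC[C@H](CC=C(C)C)[C@@]1(C)CCC=C(C)C | intermediate
7 | (2R,3S)‑5‑acetyl‑2‑methyl‑3‑(3‑methylbut‑2‑en‑1‑yl)‑2‑(4‑methylpent‑3‑en‑1‑yl)cyclopentan‑1‑one (C5 epimers/enol) | O=C1C(C(C)=O)C[C@H](CC=C(C)C)[C@@]1(C)CCC=C(C)C | intermediate
8 | 1‑bromo‑3‑methylbut‑2‑ene (prenyl bromide) | CC(C)=CCBr | starting material
9 | (2R,3S,5S)‑5‑acetyl‑2‑methyl‑3,5‑bis(3‑methylbut‑2‑en‑1‑yl)‑2‑(4‑methylpent‑3‑en‑1‑yl)cyclopentan‑1‑one | O=C1[C@](CC=C(C)C)(C(C)=O)C[C@H](CC=C(C)C)[C@@]1(C)CCC=C(C)C | intermediate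
10 | (2R,3S,5S)‑2‑methyl‑3,5‑bis(3‑methylbut‑2‑en‑1‑yl)‑2‑(4‑methylpent‑3‑en‑1‑yl)‑5‑(3‑oxobutanoyl)cyclopentan‑1‑one (lithium dianion in the flask) | O=C1[C@](CC=C(C)C)(C(=O)CC(C)=O)C[C@H](CC=C(C)C)[C@@]1(C)CCC=C(C)C | intermediate
11 | (1R,2S,3aR,7aR)‑7a‑hydroxy‑1‑methyl‑2,3a‑bis(3‑methylbut‑2‑en‑1‑yl)‑1‑(4‑methylpent‑3‑en‑1‑yl)‑2,3,3a,7a‑tetrahydro‑1H‑indene‑4,6(5H,7H)‑dione (cis‑fused; lithium salt in the flask) | O=C1CC(=O)[C@]2(CC=C(C)C)C[C@H](CC=C(C)C)[C@@](C)(CCC=C(C)C)[C@]2(O)C1 | intermediate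
12 | (1R,5S,7S,8R)‑4‑hydroxy‑8‑methyl‑5,7‑bis(3‑methylbut‑2‑en‑1‑yl)‑8‑(4‑methylpent‑3‑en‑1‑yl)bicyclo[3.3.1]non‑3‑ene‑2,9‑dione | O=C1C=C(O)[C@]2(CC=C(C)C)C[C@H](CC=C(C)C)[C@@](C)(CCC=C(C)C)[C@H]1C2=O | intermediate
13 | (1S,5R,6R,7S)‑4‑methoxy‑6‑methyl‑1,7‑bis(3‑methylbut‑2‑en‑1‑yl)‑6‑(4‑methylpent‑3‑en‑1‑yl)bicyclo[3.3.1]non‑3‑ene‑2,9‑dione | COC1=CC(=O)[C@]2(CC=C(C)C)C[C@H](CC=C(C)C)[C@@](C)(CCC=C(C)C)[C@H]1C2=O | intermediate
14 | (R)‑2‑methylbutanoyl chloride | CC[C@@H](C)C(Cl)=O | starting material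
15 | bridgehead organolithium of 13 (Li in place of the bridgehead H, configuration retained) | [Li][C@]12C(OC)=CC(=O)[C@](CC=C(C)C)(C[C@H](CC=C(C)C)[C@@]1(C)CCC=C(C)C)C2=O | intermediate
16 | (1S,5R,6R,7S)‑4‑methoxy‑6‑methyl‑5‑[(2R)‑2‑methylbutanoyl]‑1,7‑bis(3‑methylbut‑2‑en‑1‑yl)‑6‑(4‑methylpent‑3‑en‑1‑yl)bicyclo[3.3.1]non‑3‑ene‑2,9‑dione | CC[C@@H](C)C(=O)[C@]12C(OC)=CC(=O)[C@](CC=C(C)C)(C[C@H](CC=C(C)C)[C@@]1(C)CCC=C(C)C)C2=O | intermediate
17 | (1S,5S,7S,8R)‑4‑hydroxy‑8‑methyl‑1‑[(2R)‑2‑methylbutanoyl]‑5,7‑bis(3‑methylbut‑2‑en‑1‑yl)‑8‑(4‑methylpent‑3‑en‑1‑yl)bicyclo[3.3.1]non‑3‑ene‑2,9‑dione | CC[C@@H](C)C(=O)[C@]12C(=O)C=C(O)[C@](CC=C(C)C)(C[C@H](CC=C(C)C)[C@@]1(C)CCC=C(C)C)C2=O | target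

**Step count and risks**
Total step count: 8. Longest linear sequence: 8 steps (from 1 to 17).

The three steps most likely to fail are 5, 1 and 7.

Step 5 carries the most risk. The acetylation, the dianion aldol and the oxidative shift must all work in one flask, amine and benzotriazole by‑products compete for the oxidant, and the shift has to form the more crowded 7‑endo bicycle. The fallback sets out from 9 and comes back at 12; it forms each ring in its own operation and replaces the iodine(III) trigger by carbon–halogen ionisation. Acetylation of 9 under the soft‑enolisation conditions of step 3 gives isolated triketone 10. LDA (2.2 equiv, THF, −78 → 0 °C) then closes ring A to isolated aldol 11. The trianion of 11 (LDA, 3.3 equiv) is brominated with NBS at −78 °C on the γ‑carbon (C1) to give the 7‑bromo aldol F1. AgOTf/2,6‑lutidine in CH2Cl2 then ionises the C–Br bond so that C8 shifts from C9 to C1 as a halohydrin semipinacol, giving 12.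

Step 1 may fail at the alkylation of the hindered magnesium enolate with an unactivated iodide, or give insufficient ee. The fallback sets out from 1 (with 2) and comes back at 5; it builds the side chain by addition to an sp2 acceptor instead of SN2. The same copper‑catalysed addition is quenched with TMSCl to give the isolated silyl enol ether F2. Mukaiyama–Michael addition of F2 to acrolein (BF3·OEt2, MeNO2/CH2Cl2, −78 °C, then H2O) gives the keto aldehyde F3, with the quaternary centre set anti to the C3 chain. Chemoselective Wittig olefination of the aldehyde with isopropylidenetriphenylphosphorane (i‑PrPPh3I, n‑BuLi, THF, −78 → 0 °C) gives 5.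

Step 7 may fail through competing deprotonation at the vinylic carbon of the enol ether, or through ketene formation from 14, which would scramble the side‑chain centre. The fallback sets out from 13 and comes back at 16. The bridgehead organolithium 15 is added to (R)‑2‑methylbutanal, which cannot form a ketene and adds faster than it enolises, giving the carbinol F4 as a mixture at the new CH(OH) centre. Dess–Martin periodinane/NaHCO3 in CH2Cl2 then oxidises F4 to 16.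

**Further compounds**
F1 | step 5 | (1R,2S,3aR,7aR)‑7‑bromo‑7a‑hydroxy‑1‑methyl‑2,3a‑bis(3‑methylbut‑2‑en‑1‑yl)‑1‑(4‑methylpent‑3‑en‑1‑yl)‑2,3,3a,7a‑tetrahydro‑1H‑indene‑4,6(5H,7H)‑dione (C7 epimers) | O=C1CC(=O)[C@]2(CC=C(C)C)C[C@H](CC=C(C)C)[C@@](C)(CCC=C(C)C)[C@]2(O)C1Br
F2 | step 1 | trimethyl{[(3S)‑2‑methyl‑3‑(3‑methylbut‑3‑en‑1‑yl)cyclopent‑1‑en‑1‑yl]oxy}silane | C[Si](C)(C)OC1=C(C)[C@@H](CCC(C)=C)CC1
F3 | step 1 | 3‑[(1R,2S)‑1‑methyl‑2‑(3‑methylbut‑3‑en‑1‑yl)‑5‑oxocyclopentyl]propanal | O=C1CC[C@H](CCC(C)=C)[C@@]1(C)CCC=O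
F4 | step 7 | (1S,5S,6R,7S)‑5‑[(2R)‑1‑hydroxy‑2‑methylbutyl]‑4‑methoxy‑6‑methyl‑1,7‑bis(3‑methylbut‑2‑en‑1‑yl)‑6‑(4‑methylpent‑3‑en‑1‑yl)bicyclo[3.3.1]non‑3‑ene‑2,9‑dione (carbinol epimers) | CC[C@@H](C)C(O)[C@]12C(OC)=CC(=O)[C@](CC=C(C)C)(C[C@H](CC=C(C)C)[C@@]1(C)CCC=C(C)C)C2=O
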